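**Plan**

- Retrosynthesis: the trans pair of C–O bonds at C1 (the fully substituted ring carbon carrying OH and CH2OBz) and C2 (the neighbouring ring CHOH) is traced back to an epoxide on a C1=C2 cyclohexene. The ring is then cut at C1=C2 (metathesis) to a 1,7-diene, the 1,1-disubstituted alkene goes back to a ketone, and the C5–C6 bond to an aldol between protected dihydroxyacetone and pent-4-enal.
- Enabling feature: C1 and C2 are adjacent ring carbinols with their oxygens trans, C1 carries a benzoyloxymethyl group whose ester C=O sits 1,2 to C1, and the C6 hydroxyl is allylic to C1=C2 and cis to the C2 hydroxyl. A direct reductive carbonyl coupling at C1–C2 would be expected to give the cis diol with CH2OBz equatorial, so the alkene is used instead.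
- Forward order: the aldol joins C5–C6 (C7–C1–C6 from the ketone, C5–C2 from the aldehyde); benzoylation and methylenation follow; metathesis closes the only ring, the six-membered carbocycle, at C1=C2; then desilylation, primary benzoylation, epoxidation and ester-assisted epoxide opening.
- Stereochemistry: C5 and C6 come from the catalyst-controlled syn-aldol; C2 from epoxidation directed by the C6 hydroxyl; C1 by inversion when the carbonyl oxygen of the C7 benzoate opens the epoxide at C1.

Key step: step 4

Assumption: O-tert-butyl-threonine of the L series is taken to give the (3R,4S) syn-aldol of protected dihydroxyacetone, so the D-configured catalyst is specified for the (3S,4R) series needed here; if the sense is the reverse, the enantiomeric catalyst is used.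

Step 1
Reactants: 1 1,3-bis[(tert-butyldimethylsilyl)oxy]propan-2-one; 2 pent-4-enal
Product: 3 (3S,4R)-1,3-bis[(tert-butyldimethylsilyl)oxy]-4-hydroxyoct-7-en-2-one
Conditions: O-tert-butyl-D-threonine (20 mol%), 1 (3 equiv), NMP/H2O 97:3, 4 °C, slow addition of 2
Reagents that add atoms: none
Why: Primary-amine enamine catalysis (direct syn-aldol of protected dihydroxyacetone): the (Z)-enamine, held by an N–H···O hydrogen bond to the silyloxy oxygen, attacks the acid-activated aldehyde, so catalyst control should set both new stereocentres, C3 (S) and C4 (R), in the syn (threo) relationship.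

Step 2
Reactants: 3 (3S,4R)-1,3-bis[(tert-butyldimethylsilyl)oxy]-4-hydroxyoct-7-en-2-one
Product: 4 (3S,4R)-1,3-bis[(tert-butyldimethylsilyl)oxy]-2-oxooct-7-en-4-yl benzoate
Conditions: BzCl (1.3 equiv), pyridine, DMAP (10 mol%), CH2Cl2, 0 °C
Reagents that add atoms: benzoyl chloride, O=C(Cl)c1ccccc1
Why: Nucleophile-catalysed O-acylation of the only free hydroxyl puts the C5 benzoate of the target in place and blocks retro-aldol cleavage; the weak base and low temperature should avoid β-elimination and silyl migration, and no stereocentre is touched.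

Step 3
Reactants: 4 (3S,4R)-1,3-bis[(tert-butyldimethylsilyl)oxy]-2-oxooct-7-en-4-yl benzoate
Product: 5 (3R,4R)-3-[(tert-butyldimethylsilyl)oxy]-2-{[(tert-butyldimethylsilyl)oxy]methyl}octa-1,7-dien-4-yl benzoate
Conditions: Zn, CH2Br2, TiCl4, THF/CH2Cl2, 0 °C to rt
Reagents that add atoms: dibromomethane, BrCBr
Why: Takai–Lombardo methylenation: the non-basic zinc/titanium gem-dimetallic methylene reagent should convert the ketone, but not the benzoate, into the 1,1-disubstituted alkene without enolisation, so the α-stereocentre and the β-benzoyloxy group should survive (the descriptor at C3 changes only because the priorities change).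

Step 4
Reactants: 5 (3R,4R)-3-[(tert-butyldimethylsilyl)oxy]-2-{[(tert-butyldimethylsilyl)oxy]methyl}octa-1,7-dien-4-yl benzoate
Product: 6 (1R,2R)-2-[(tert-butyldimethylsilyl)oxy]-3-{[(tert-butyldimethylsilyl)oxy]methyl}cyclohex-3-en-1-yl benzoate
Conditions: second-generation Grubbs catalyst RuCl2(=CHPh)(PCy3)(H2IMes) (5 mol%), toluene (0.005 M), 80 °C
Reagents that add atoms: none
Why: Ring-closing olefin metathesis: the ruthenium alkylidene is loaded onto the unhindered monosubstituted alkene (C2), and the resulting C2 alkylidene adds across the 1,1-disubstituted alkene at C1 through a ruthenacyclobutane whose cycloreversion releases ethene and the C1=C2 bond. The closest known reaction type is the ring-closing metathesis of oxygenated 1,7-dienes with a 2-(alkoxymethyl)allyl terminus to trisubstituted cyclohexenes, as used for carbasugars. The one ring formed, the six-membered carbocycle C1–C6, is closed by a [2+2]/retro-[2+2] sequence at C1=C2 and not by a polar exo or endo cyclisation. No stereocentre is created and C5 and C6 pass through unchanged under the neutral conditions; the step provides the C1=C2 alkene from which C2 (step 7) and C1 (step 8) are set stereospecifically. The step needs ring closure to win over cross-metathesis and over double-bond migration into the allylic silyl ether; the strain-free six-membered ring, high dilution and the bulky silyl ethers flanking the 1,1-disubstituted alkene, which make it inert to intermolecular metathesis, should secure this.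

Step 5
Reactants: 6 (1R,2R)-2-[(tert-butyldimethylsilyl)oxy]-3-{[(tert-butyldimethylsilyl)oxy]methyl}cyclohex-3-en-1-yl benzoate
Product: 7 (1R,2R)-2-hydroxy-3-(hydroxymethyl)cyclohex-3-en-1-yl benzoate
Conditions: HF·pyridine, THF/pyridine, 0 °C to rt
Reagents that add atoms: none
Why: Fluoride-mediated cleavage of both silyl ethers under buffered, weakly acidic conditions, under which the C5 benzoate should neither hydrolyse nor migrate to the neighbouring C6 hydroxyl.

Step 6
Reactants: 7 (1R,2R)-2-hydroxy-3-(hydroxymethyl)cyclohex-3-en-1-yl benzoate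
Product: 8 [(5R,6R)-5-(benzoyloxy)-6-hydroxycyclohex-1-en-1-yl]methyl benzoate
Conditions: BzCl (1.05 equiv), 2,4,6-collidine, CH2Cl2, −78 to −40 °C
Reagents that add atoms: benzoyl chloride, O=C(Cl)c1ccccc1
Why: Sterically controlled selective acylation: the primary allylic hydroxyl should react far faster than the secondary C6 hydroxyl, which is flanked by the C5 benzoate and the trisubstituted alkene, and the weak hindered base should not trigger acyl migration.

Step 7
Reactants: 8 [(5R,6R)-5-(benzoyloxy)-6-hydroxycyclohex-1-en-1-yl]methyl benzoate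
Product: 9 [(1S,2S,3R,6R)-3-(benzoyloxy)-2-hydroxy-7-oxabicyclo[4.1.0]heptan-1-yl]methyl benzoate
Conditions: VO(acac)2 (5 mol%), t-BuOOH (1.5 equiv, in decane), CH2Cl2, 0 °C to rt
Reagents that add atoms: tert-butyl hydroperoxide, CC(C)(C)OO
Why: Hydroxyl-directed epoxidation of a cyclic allylic alcohol: the vanadium alkoxide formed at the C6 hydroxyl delivers the peroxide oxygen to C1=C2 on the face of that hydroxyl, which fixes the C2 oxygen cis to the C6 hydroxyl (the final C2 configuration) and places the CH2OBz group on the opposite face.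

Step 8
Reactants: 9 [(1S,2S,3R,6R)-3-(benzoyloxy)-2-hydroxy-7-oxabicyclo[4.1.0]heptan-1-yl]methyl benzoate
Product: 11 [(1S,2S,3R,6R)-3-(benzoyloxy)-1,2,6-trihydroxycyclohexyl]methyl benzoate, via 2-phenyl-1,3-dioxolan-2-ylium ion 10 (not isolated)
Conditions: TfOH (1.1 equiv), CH2Cl2, −78 °C; then H2O/THF, −78 to 0 °C
Reagents that add atoms: water, O
Why: Acid-induced epoxy ester rearrangement with neighbouring-group participation (the same type as the acid-promoted epoxy ester to ortho ester rearrangement of 2,3-epoxy alcohol esters): the carbonyl oxygen of the C7 benzoate opens the protonated epoxide at the tertiary carbon C1 in a 5-exo mode with inversion, which sets C1 (oxygen trans to the C2 and C6 hydroxyls, CH2 cis to them) while the epoxide oxygen stays on C2, and water then cleaves the acyloxonium ion to the tertiary alcohol and the primary benzoate.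

**Compound list**

1 | 1,3-bis[(tert-butyldimethylsilyl)oxy]propan-2-one | CC(C)(C)[Si](C)(C)OCC(=O)CO[Si](C)(C)C(C)(C)C | starting material
2 | pent-4-enal | C=CCCC=O | starting material
3 | (3S,4R)-1,3-bis[(tert-butyldimethylsilyl)oxy]-4-hydroxyoct-7-en-2-one | C=CCC[C@@H](O)[C@@H](C(=O)CO[Si](C)(C)C(C)(C)C)O[Si](C)(C)C(C)(C)C | intermediate
4 | (3S,4R)-1,3-bis[(tert-butyldimethylsilyl)oxy]-2-oxooct-7-en-4-yl benzoate | C=CCC[C@@H](OC(=O)c1ccccc1)[C@@H](C(=O)CO[Si](C)(C)C(C)(C)C)O[Si](C)(C)C(C)(C)C | intermediate
5 | (3R,4R)-3-[(tert-butyldimethylsilyl)oxy]-2-{[(tert-butyldimethylsilyl)oxy]methyl}octa-1,7-dien-4-yl benzoate | C=CCC[C@@H](OC(=O)c1ccccc1)[C@@H](C(=C)CO[Si](C)(C)C(C)(C)C)O[Si](C)(C)C(C)(C)C | intermediate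
6 | (1R,2R)-2-[(tert-butyldimethylsilyl)oxy]-3-{[(tert-butyldimethylsilyl)oxy]methyl}cyclohex-3-en-1-yl benzoate | CC(C)(C)[Si](C)(C)OCC1=CCC[C@@H](OC(=O)c2ccccc2)[C@@H]1O[Si](C)(C)C(C)(C)C | intermediate
7 | (1R,2R)-2-hydroxy-3-(hydroxymethyl)cyclohex-3-en-1-yl benzoate | OCC1=CCC[C@@H](OC(=O)c2ccccc2)[C@@H]1O | intermediate
8 | [(5R,6R)-5-(benzoyloxy)-6-hydroxycyclohex-1-en-1-yl]methyl benzoate | O=C(OCC1=CCC[C@@H](OC(=O)c2ccccc2)[C@@H]1O)c1ccccc1 | intermediate
9 | [(1S,2S,3R,6R)-3-(benzoyloxy)-2-hydroxy-7-oxabicyclo[4.1.0]heptan-1-yl]methyl benzoate (epoxide oxygen cis to the C6 hydroxyl) | O=C(OC[C@@]12O[C@@H]1CC[C@@H](OC(=O)c1ccccc1)[C@@H]2O)c1ccccc1 | intermediate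
10 | (5S,6S,7R,10R)-7-(benzoyloxy)-6,10-dihydroxy-2-phenyl-1,3-dioxaspiro[4.5]decan-2-ylium ion (triflate counter-ion; ring oxygen at the spiro carbon trans to both hydroxyls) | C1O[C+](c2ccccc2)O[C@]13[C@H](O)CC[C@@H](OC(=O)c2ccccc2)[C@@H]3O | intermediate
11 | [(1S,2S,3R,6R)-3-(benzoyloxy)-1,2,6-trihydroxycyclohexyl]methyl benzoate | O=C(OC[C@]1(O)[C@H](O)CC[C@@H](OC(=O)c2ccccc2)[C@@H]1O)c1ccccc1 | target

**Step count and risks**

Total step count: 8. Longest linear sequence: 8 steps (from 1 and 2).

Steps most likely to fail: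

Step 1. The unbranched, enolisable aldehyde may self-condense faster than the enamine captures it, and the syn/anti and facial discrimination may be incomplete. The fallback sets out from 2 and returns at 7. Compound 2 is combined with 2,2-dimethyl-1,3-dioxan-5-one F1 under (S)-proline catalysis (DMF, 2 °C) to give the anti-aldol (S)-4-[(S)-1-hydroxypent-4-en-1-yl]-2,2-dimethyl-1,3-dioxan-5-one F2, which has the correct C6 and the opposite C5 configuration. Methylenation with Zn/CH2Br2/TiCl4 should give (S)-1-[(R)-2,2-dimethyl-5-methylidene-1,3-dioxan-4-yl]pent-4-en-1-ol F3. A Mitsunobu reaction with benzoic acid (PPh3, DIAD) inverts C5 and installs its benzoate in one operation, giving (R)-1-[(R)-2,2-dimethyl-5-methylidene-1,3-dioxan-4-yl]pent-4-en-1-yl benzoate F4. Ring-closing metathesis with the same ruthenium catalyst should give the bicyclic acetonide (8R,8aR)-2,2-dimethyl-6,7,8,8a-tetrahydro-4H-1,3-benzodioxin-8-yl benzoate F5, and aqueous acetic acid removes the acetonide to give 7.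

Step 8. The ester carbonyl or water may attack C2 instead of C1, and the benzoyl group may wander among the hydroxyls while the acyloxonium ion is hydrolysed. The fallback sets out from 7 and returns at 11; it brings the C1 oxygen in from water and installs the primary benzoate last. Silylation of the primary hydroxyl of 7 (TBSCl, imidazole, −20 °C) gives (1R,2R)-3-{[(tert-butyldimethylsilyl)oxy]methyl}-2-hydroxycyclohex-3-en-1-yl benzoate F6. The same directed epoxidation gives (1S,2S,3R,6R)-1-{[(tert-butyldimethylsilyl)oxy]methyl}-2-hydroxy-7-oxabicyclo[4.1.0]heptan-3-yl benzoate F7. Dilute aqueous HClO4 in THF should open the protonated epoxide at the tertiary carbon with inversion (the C5 benzoate can assist only from the same face) and cleave the silyl ether, giving (1R,2S,3S,4R)-2,3,4-trihydroxy-3-(hydroxymethyl)cyclohexyl benzoate F8. Selective benzoylation of the primary hydroxyl (BzCl, collidine, −40 °C) gives 11.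

Step 3. The hindered α,α'-dioxygenated carbonyl may not react, or the β-benzoate may be eliminated by enolisation. The fallback sets out from 4 and returns at 6; it closes the same C1–C2 bond reductively and then removes both oxygens. Ozonolysis of 4 (O3, then Me2S) gives the keto aldehyde (4R,5S)-5,7-bis[(tert-butyldimethylsilyl)oxy]-1,6-dioxoheptan-4-yl benzoate F9. SmI2-mediated pinacol cyclisation (THF, t-BuOH, −78 °C) should give the cis-diol (1R,2S,3R,4R)-2-[(tert-butyldimethylsilyl)oxy]-3-{[(tert-butyldimethylsilyl)oxy]methyl}-3,4-dihydroxycyclohexyl benzoate F10; either cis diastereomer serves, since both new centres are removed again. Thiocarbonyldiimidazole converts it into the cis-fused cyclic thionocarbonate of F10, 4-[(tert-butyldimethylsilyl)oxy]-3a-{[(tert-butyldimethylsilyl)oxy]methyl}-2-thioxohexahydro-1,3-benzodioxol-5-yl benzoate F11, and Corey–Winter elimination with P(OMe)3 at 110 °C gives 6.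

**Further compounds**

F1 | step 1 | 2,2-dimethyl-1,3-dioxan-5-one | CC1(C)OCC(=O)CO1
F2 | step 1 | (S)-4-[(S)-1-hydroxypent-4-en-1-yl]-2,2-dimethyl-1,3-dioxan-5-one | C=CCC[C@H](O)[C@@H]1OC(C)(C)OCC1=O
F3 | step 1 | (S)-1-[(R)-2,2-dimethyl-5-methylidene-1,3-dioxan-4-yl]pent-4-en-1-ol | C=CCC[C@H](O)[C@@H]1OC(C)(C)OCC1=C
F4 | step 1 | (R)-1-[(R)-2,2-dimethyl-5-methylidene-1,3-dioxan-4-yl]pent-4-en-1-yl benzoate | C=CCC[C@@H](OC(=O)c1ccccc1)[C@@H]1OC(C)(C)OCC1=C
F5 | step 1 | (8R,8aR)-2,2-dimethyl-6,7,8,8a-tetrahydro-4H-1,3-benzodioxin-8-yl benzoate | CC1(C)OCC2=CCC[C@@H](OC(=O)c3ccccc3)[C@@H]2O1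
F6 | step 8 | (1R,2R)-3-{[(tert-butyldimethylsilyl)oxy]methyl}-2-hydroxycyclohex-3-en-1-yl benzoate | CC(C)(C)[Si](C)(C)OCC1=CCC[C@@H](OC(=O)c2ccccc2)[C@@H]1O
F7 | step 8 | (1S,2S,3R,6R)-1-{[(tert-butyldimethylsilyl)oxy]methyl}-2-hydroxy-7-oxabicyclo[4.1.0]heptan-3-yl benzoate | CC(C)(C)[Si](C)(C)OC[C@@]12O[C@@H]1CC[C@@H](OC(=O)c1ccccc1)[C@@H]2O
F8 | step 8 | (1R,2S,3S,4R)-2,3,4-trihydroxy-3-(hydroxymethyl)cyclohexyl benzoate | OC[C@]1(O)[C@H](O)CC[C@@H](OC(=O)c2ccccc2)[C@@H]1O
F9 | step 3 | (4R,5S)-5,7-bis[(tert-butyldimethylsilyl)oxy]-1,6-dioxoheptan-4-yl benzoate | O=CCC[C@@H](OC(=O)c1ccccc1)[C@@H](C(=O)CO[Si](C)(C)C(C)(C)C)O[Si](C)(C)C(C)(C)C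
F10 | step 3 | (1R,2S,3R,4R)-2-[(tert-butyldimethylsilyl)oxy]-3-{[(tert-butyldimethylsilyl)oxy]methyl}-3,4-dihydroxycyclohexyl benzoate (cis-3,4-diol) | CC(C)(C)[Si](C)(C)OC[C@@]1(O)[C@H](O)CC[C@@H](OC(=O)c2ccccc2)[C@@H]1O[Si](C)(C)C(C)(C)C
F11 | step 3 | 4-[(tert-butyldimethylsilyl)oxy]-3a-{[(tert-butyldimethylsilyl)oxy]methyl}-2-thioxohexahydro-1,3-benzodioxol-5-yl benzoate (cis-fused cyclic thionocarbonate of F10) | CC(C)(C)[Si](C)(C)OC[C@]12OC(=S)O[C@@H]2CC[C@@H](OC(=O)c2ccccc2)[C@@H]1O[Si](C)(C)C(C)(C)C
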